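## Structural features

The target is a trans-3,4-dibenzyl-γ-butyrolactone. In the five-membered lactone (O1, C2(=O), C3, C4, C5), C3 carries the guaiacyl ring G (4-hydroxy-3-methoxyphenyl) through the methylene C7', and C4 carries the syringyl ring S (4-hydroxy-3,5-dimethoxyphenyl) through the methylene C7. C3 and C4 are adjacent stereocentres, both R, with the two benzyl arms trans. C3 lies α to the lactone carbonyl and can be epimerised, trans being the more stable arrangement, whereas C4 has no acidifying neighbour and must be installed in the correct absolute sense from the start. The fragile groups are the two electron-rich free phenols (oxidation, quinone-methide formation in benzylic intermediates), the lactone (nucleophiles, hydroxide) and the C3–H bond (base). The real difficulty is that rings G and S differ by one methoxy group only, so each must be delivered to its own carbon without any symmetry shortcut while C4 is fixed as R. C4 is a methine bonded to ring carbon C3, the oxymethylene C5 and the benzylic C7. That is the pattern left when a lactone-fused cyclopropane containing an extra C3–C7 bond is opened at C7 by an aryl nucleophile; the key step sends ring S to C7 and then captures the C3 enolate with the benzylic electrophile of ring G.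

## Logic of the disconnections

**14 ⇒ 13.** The two phenolic O–H bonds are replaced by O–CH2Ph bonds. Benzyl ethers survive Grignard formation, organocopper chemistry, enolate alkylation and hot chloride, and both fall in one neutral hydrogenolysis. The demand is that 13 holds no other reducible group, which is the case.

**13 ⇒ 12.** A C3–CO2Et bond is added back. C3 becomes a malonate-type carbon, which makes its enolate easy to form and alkylate and makes the cyclopropane of the next disconnection electrophilic. The C3 configuration of 12 then no longer matters, because the forward step removes the ester and lets C3 settle trans to the fixed C4. The forward step must cleave the ethyl ester without opening the lactone.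

**12 ⇒ 5 + 8 + 10.** The bonds C7–C(ring S) and C3–C7' are cut and a C3–C7 bond is drawn in its place. This leaves a small chiral bicycle, an aryl nucleophile and a benzylic electrophile, so both arms are attached in one operation and C4 is never a reacting centre. The forward step needs attack at the cyclopropane CH2 and not at the ring-fusion carbon or a carbonyl, and the enolate 11 must be alkylated on carbon before it is quenched.

**5 ⇒ 1 + 2.** The bonds C3–C7, C3–C4 and O1–C2 are cut. The central carbon of 2 acts twice as a nucleophile and 1 serves as a chiral 1,2-dielectrophile whose oxygen ends up as O1. The gain is a one-step, chiral-pool entry to the only stereocentre that matters. The demand is that the epoxide CH2 of 1 reacts before the C–Cl carbon, since the opposite order gives the enantiomer; the sequence passes through 3 and 4.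

**8 ⇒ 7 ⇒ 6.** The C–Mg bond is traced to a C–Br bond and the O–CH2Ph bond to the free phenol. The forward steps are an O-alkylation and a magnesium insertion into an electron-rich aryl bromide.

**10 ⇒ 9.** The C–Br bond is traced to the C–OH bond of a purchasable benzylic alcohol. The forward step must give a reactive, self-condensing bromide cleanly enough to be used at once.

## Other disconnections considered

**Alternative 1:** The cut is C2–C3, with the C7'–H bond formed in the same event.

- **Forward step.** The selenocarbonate A1 would give up its selenium to a silyl radical under azo initiation with a silane hydrogen donor. The resulting alkoxycarbonyl radical on C2 adds 5-exo-trig to C3 of the styrene-type C3=C7' double bond, and the benzylic C7' radical, stabilised by ring G, takes a hydrogen atom to give A2, which is identical with 13.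
- **In favour.** The lactone and C3 are made in one neutral step that tolerates benzyl ethers, and the regiochemistry is dictated by the benzylic radical. There is no ester to remove afterwards, so A2 is one hydrogenolysis from 14. On post-key-step economy this alternative is better than the chosen plan by one operation.
- **Against.** C4 must already be present in A1 as an enantioenriched, 2-branched homoallylic alcohol. The absolute stereochemical problem is only moved upstream and would cost an auxiliary- or catalyst-based sequence plus an olefination, against the one-step chiral-pool access to 5. C3 is set kinetically through a chair-like transition state with the C4 arm pseudo-equatorial, which favours trans but seldom completely. Selenium reagents and a phosgene-type carbonylating agent are needed, and premature reduction of the acyl radical is a competing path.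
- **Comparison.** On the final C3 outcome the two plans are equal, since both can fall back on the thermodynamic trans preference. On structure the key product is the same protected lactone. Overall the chosen plan is shorter and avoids the toxic selenium chemistry.

**Alternative 2:** The cut removes two C–C bonds of ring G, so the arene is built last.

- **Forward step.** The lactone ester A3, whose C3 carries a CH2–C(CHO)=CH–NMe2 arm, would be condensed with methoxyacetone A4 under a potassium alkoxide. The methyl and methoxymethyl carbons of A4 each bond to one of the two electrophilic carbons of the aminoacrolein, and loss of water and dimethylamine aromatises the ring to give A5.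
- **In favour.** The ketone oxygen becomes the phenol and the methoxy group of A4 becomes the ring G methoxy group. Either orientation of A4 gives the same arene, so regiochemistry is not an issue. Ring G arrives unprotected and no labile electron-rich benzylic bromide is needed; on these two points it is better than the chosen plan.
- **Against.** Ring G is a commodity aromatic, so building it de novo adds steps: a three-carbon arm must be placed on C3 and converted into the aminoacrolein. The alkoxide conditions threaten the lactone and the quaternary malonate-type centre of A3 through ring opening, transesterification and retro-Claisen cleavage, and A4 can self-condense.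
- **Comparison.** C4 and ring S would still come from the same cyclopropane opening, so on the central stereochemical issue the two plans are equal. They are also equal after the key step, since A5 still needs ester removal and one hydrogenolysis. The chosen plan attaches ring G in the same flask as ring S and is several operations shorter.

**Alternative 3:** The cut removes both C–O bonds of O1.

- **Forward step.** The prochiral cyclobutanone A6 would be oxidised by a Baeyer–Villiger monooxygenase with air and cofactor recycling. One of the two enantiotopic CH2 groups migrates to oxygen with retention through a Criegee-type intermediate, giving lactone A7. Its enolate would then be benzylated with 10 anti to the C4 arm to give 13.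
- **In favour.** The desymmetrisation is catalytic, aqueous and run near ambient temperature, and no ester has to be installed and removed. It needs neither an alkylating epoxide nor an organocopper step; on reagent hazard it is better than the chosen plan. The anti alkylation of a 4-benzyl butyrolactone is a dependable way to set C3, equal in reliability to the equilibration used here.
- **Against.** The sense and level of enantioselection depend on the enzyme and would have to be found by screening for this bulky, poorly water-soluble substrate, whereas the chosen plan takes C4 from a reagent with a predictable stereochemical course. A6 needs about three steps (ketene cycloaddition to an allylarene and dechlorination), and the second arm needs a separate strong-base step at low temperature.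
- **Comparison.** The overall step count is about equal. The mechanisms differ in that stereocontrol comes from the enzyme pocket rather than from the substrate.

Key step: step 5

Remarks on the chemistry (assumptions):
- 4-(Benzyloxy)-3-methoxybenzyl alcohol 9 is treated as a purchasable starting material.
- Compound 12 is drawn as the C3 epimer expected from anti alkylation; the other epimer would converge on 13 because C3 is reset in step 6.
- DMPU is N,N'-dimethylpropyleneurea.

## Route

Step 1
Reactants: 1 (R)-epichlorohydrin [(2R)-2-(chloromethyl)oxirane]; 2 diethyl malonate
Product: 5 ethyl (1S,5R)-2-oxo-3-oxabicyclo[3.1.0]hexane-1-carboxylate, via epoxymalonate 3 (not isolated), via cyclopropylcarbinol diester 4 (not isolated)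
Conditions: NaOEt (1.0 equiv), EtOH, rt then reflux
Reagents that add atoms: none
Why: Malonate–epichlorohydrin annulation: the sodium enolate of 2 opens the epoxide of 1 at its CH2, the chlorohydrin alkoxide closes to epoxide 3 without touching the stereocentre, and the re-formed enolate opens 3 at its CH carbon (3-exo-tet, inversion) to give 4, whose alkoxide lactonises onto the cis ester. The stereocentre of 1 thereby becomes C5 of 5 (R), and C1 (S) follows because the lactone can only be cis-fused to the cyclopropane.

Step 2
Reactants: 6 4-bromo-2,6-dimethoxyphenol
Product: 7 2-(benzyloxy)-5-bromo-1,3-dimethoxybenzene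
Conditions: BnBr, K2CO3, DMF, 60 °C
Reagents that add atoms: benzyl bromide, BrCc1ccccc1
Why: Williamson ether synthesis; the phenoxide of 6 is alkylated on oxygen by the benzylic bromide, and a polar aprotic solvent overcomes the hindrance of the two flanking methoxy groups.

Step 3
Reactants: 7 2-(benzyloxy)-5-bromo-1,3-dimethoxybenzene
Product: 8 [4-(benzyloxy)-3,5-dimethoxyphenyl]magnesium bromide (THF solution, titrated and used directly)
Conditions: Mg turnings, I2 (cat.), THF, 50 °C
Reagents that add atoms: magnesium, [Mg]
Why: Grignard formation by insertion of magnesium into the aryl C–Br bond; aryl methyl and aryl benzyl ethers are inert to the reagent, and slow addition of 7 keeps homocoupling low.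

Step 4
Reactants: 9 4-(benzyloxy)-3-methoxybenzyl alcohol
Product: 10 4-(benzyloxy)-3-methoxybenzyl bromide
Conditions: PBr3 (0.4 equiv), CH2Cl2, 0 °C
Reagents that add atoms: phosphorus tribromide, BrP(Br)Br
Why: Bromination of a primary benzylic alcohol through its phosphite ester with SN2 displacement by bromide; the masked phenol and the low temperature keep the electron-rich bromide from self-condensing, and it is used promptly.

Step 5
Reactants: 5 ethyl (1S,5R)-2-oxo-3-oxabicyclo[3.1.0]hexane-1-carboxylate; 8 [4-(benzyloxy)-3,5-dimethoxyphenyl]magnesium bromide; 10 4-(benzyloxy)-3-methoxybenzyl bromide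
Product: 12 ethyl (3R,4R)-3-[4-(benzyloxy)-3-methoxybenzyl]-4-[4-(benzyloxy)-3,5-dimethoxybenzyl]-2-oxotetrahydrofuran-3-carboxylate, via bromomagnesium enolate 11 (not isolated)
Conditions: 8 (1.15 equiv), CuI (10 mol %), THF, −40 → −20 °C; then 10 (1.5 equiv), DMPU, Bu4NI (cat.), −20 → 40 °C; aq. NH4Cl
Reagents that add atoms: none
Why: Transmetallation of 8 with catalytic CuI gives an aryl species of monovalent copper that attacks the unsubstituted cyclopropane carbon (C6 of 5, the future C7) in an SN2-like homoconjugate addition, formally an oxidative addition across the C1–C6 bond to trivalent copper followed by reductive elimination; this forms the C7–ring S bond and releases the chelated bromomagnesium enolate 11, whose charge is shared by the lactone and ester carbonyls. The closest known reaction type is the copper-catalysed Grignard opening of cyclopropane-1,1-dicarbonyl compounds, joined to the in-flask alkylation of the resulting malonate-type enolate as in conjugate addition–enolate trapping. No ring is closed; the three-membered ring is opened and the lactone ring is left intact. Regioselectivity is needed between the CH2 and the ring-fusion CH (C5 of 5, the future C4): the CH2 is primary and its bond to C1 lies outside the lactone ring, where it is better aligned with the carbonyl π systems, whereas the ring-fusion carbon is secondary and shielded. Chemoselectivity over the two carbonyl groups rests on the soft copper nucleophile and the low temperature, and only a small excess of 8 is used because surplus aryl-metal would couple with 10. DMPU loosens the magnesium chelate and iodide converts 10 into the more reactive benzylic iodide, so that C-alkylation forms the C3–C7' bond. The new quaternary stereocentre C3 is controlled by the adjacent C4 arm, the electrophile approaching the enolate face anti to it (3R); this centre is erased in step 6, so imperfect selectivity does no harm. The stereocentre inherited from 5 is not a reacting centre and keeps its configuration as C4 (R).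

Step 6
Reactants: 12 ethyl (3R,4R)-3-[4-(benzyloxy)-3-methoxybenzyl]-4-[4-(benzyloxy)-3,5-dimethoxybenzyl]-2-oxotetrahydrofuran-3-carboxylate
Product: 13 (3R,4R)-3-[4-(benzyloxy)-3-methoxybenzyl]-4-[4-(benzyloxy)-3,5-dimethoxybenzyl]dihydrofuran-2(3H)-one
Conditions: LiCl (3 equiv), H2O (2 equiv), DMSO, 150 °C; then DBU (cat.), PhMe, 80 °C
Reagents that add atoms: none
Why: Krapcho dealkoxycarbonylation: chloride dealkylates the ethyl ester, the carboxylate loses CO2 and water protonates the lactone enolate. C3–H is the only epimerisable centre, and the DBU treatment lets it settle trans to the fixed C4 arm, the more stable arrangement of 3,4-dibenzyl butyrolactones, giving (3R,4R).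

Step 7
Reactants: 13 (3R,4R)-3-[4-(benzyloxy)-3-methoxybenzyl]-4-[4-(benzyloxy)-3,5-dimethoxybenzyl]dihydrofuran-2(3H)-one
Product: 14 (3R,4R)-3-(4-hydroxy-3-methoxybenzyl)-4-(4-hydroxy-3,5-dimethoxybenzyl)dihydrofuran-2(3H)-one
Conditions: H2 (1 atm), 10% Pd/C, EtOAc–EtOH, rt
Reagents that add atoms: none
Why: Hydrogenolysis of both aryl benzyl ethers over Pd/C; the lactone, the aryl methyl ethers and the unoxygenated benzylic CH2 groups are inert, and the neutral medium leaves C3 and C4 untouched.

## Compound list

1 | (R)-epichlorohydrin, (2R)-2-(chloromethyl)oxirane | ClC[C@H]1CO1 | starting material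
2 | diethyl malonate | CCOC(=O)CC(=O)OCC | starting material
3 | diethyl 2-{[(2R)-oxiran-2-yl]methyl}propanedioate (not isolated) | CCOC(=O)C(C[C@@H]1CO1)C(=O)OCC | intermediate
4 | diethyl (2R)-2-(hydroxymethyl)cyclopropane-1,1-dicarboxylate, present as its sodium alkoxide (not isolated) | CCOC(=O)C1(C(=O)OCC)C[C@H]1CO | intermediate
5 | ethyl (1S,5R)-2-oxo-3-oxabicyclo[3.1.0]hexane-1-carboxylate | O=C1OC[C@@H]2C[C@]12C(=O)OCC | intermediate
6 | 4-bromo-2,6-dimethoxyphenol | COc1cc(Br)cc(OC)c1O | starting material
7 | 2-(benzyloxy)-5-bromo-1,3-dimethoxybenzene | COc1cc(Br)cc(OC)c1OCc1ccccc1 | intermediate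
8 | [4-(benzyloxy)-3,5-dimethoxyphenyl]magnesium bromide | COc1cc([Mg]Br)cc(OC)c1OCc1ccccc1 | intermediate
9 | 4-(benzyloxy)-3-methoxybenzyl alcohol | COc1cc(CO)ccc1OCc1ccccc1 | starting material
10 | 4-(benzyloxy)-3-methoxybenzyl bromide | COc1cc(CBr)ccc1OCc1ccccc1 | intermediate
11 | bromomagnesium enolate of ethyl (4R)-4-[4-(benzyloxy)-3,5-dimethoxybenzyl]-2-oxotetrahydrofuran-3-carboxylate (not isolated) | CCOC(=O)C1=C(O[Mg]Br)OC[C@@H]1Cc1cc(OC)c(OCc2ccccc2)c(OC)c1 | intermediate
12 | ethyl (3R,4R)-3-[4-(benzyloxy)-3-methoxybenzyl]-4-[4-(benzyloxy)-3,5-dimethoxybenzyl]-2-oxotetrahydrofuran-3-carboxylate | CCOC(=O)[C@]1(Cc2ccc(OCc3ccccc3)c(OC)c2)C(=O)OC[C@@H]1Cc1cc(OC)c(OCc2ccccc2)c(OC)c1 | intermediate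
13 | (3R,4R)-3-[4-(benzyloxy)-3-methoxybenzyl]-4-[4-(benzyloxy)-3,5-dimethoxybenzyl]dihydrofuran-2(3H)-one | COc1cc(C[C@H]2C(=O)OC[C@@H]2Cc2cc(OC)c(OCc3ccccc3)c(OC)c2)ccc1OCc1ccccc1 | intermediate
14 | (3R,4R)-3-(4-hydroxy-3-methoxybenzyl)-4-(4-hydroxy-3,5-dimethoxybenzyl)dihydrofuran-2(3H)-one | COc1cc(C[C@H]2C(=O)OC[C@@H]2Cc2cc(OC)c(O)c(OC)c2)ccc1O | target

## Step count and least certain steps

Total: 7 steps. Longest linear sequence: 5 steps (steps 2, 3, 5, 6, 7, from 6 to 14).

**Step 5 (key step).** The most likely failure is sluggish C-alkylation of the chelated, doubly stabilised bromomagnesium enolate. The benzylic bromide would then be used up by copper-catalysed coupling with leftover aryl-metal or by self-condensation, and work-up would return the unalkylated lactone ester. Carbonyl addition by the Grignard reagent is a second risk if the mixture warms before the cyclopropane is consumed. The fallback separates the two bond formations. It sets out from 5 and 8: the copper-catalysed opening alone is run and quenched with aqueous NH4Cl to give ethyl (4R)-4-[4-(benzyloxy)-3,5-dimethoxybenzyl]-2-oxotetrahydrofuran-3-carboxylate F1 as a mixture of C3 epimers. F1 is then alkylated with 10 and K2CO3 in acetone at reflux, a classical malonate-type alkylation of a potassium enolate, and the route is rejoined at 12.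

**Step 6.** Chloride may open the lactone at C5 in competition with dealkylation of the ethyl ester, which is slowed by the neighbouring quaternary carbon. Protonation of the enolate may also leave part of the material as the cis C3 epimer if equilibration is incomplete. The fallback sets out from 12: saponification with LiOH in aqueous THF cleaves the ester and opens the lactone to 2-[4-(benzyloxy)-3-methoxybenzyl]-2-{(2R)-1-[4-(benzyloxy)-3,5-dimethoxyphenyl]-3-hydroxypropan-2-yl}propanedioic acid F2 (dilithium salt, free diacid after acidification). Heating in toluene relactonises it to (4R)-3-[4-(benzyloxy)-3-methoxybenzyl]-4-[4-(benzyloxy)-3,5-dimethoxybenzyl]-2-oxotetrahydrofuran-3-carboxylic acid F3, which loses CO2 thermally; the same DBU equilibration then gives 13, where the route is rejoined.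

**Step 1.** Some direct displacement of chloride may compete with epoxide opening. That pathway leads to the enantiomeric bicycle and so erodes enantiomeric purity, and ethoxide can also open the product lactone and lower the return. The fallback sets out from 2. (R)-Glycidol F4 is converted with triflic anhydride and 2,6-lutidine in CH2Cl2 at −78 °C into (2S)-oxiran-2-ylmethyl trifluoromethanesulfonate F5. The sodium enolate of 2 (NaH, THF) displaces the triflate directly, without involving the stereocentre, and so gives 3 in the flask. Compound 3 then closes through 4 to 5 on warming as in the main route, which is rejoined at 3 and hence at 5.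

**Step 3.** Initiation of the electron-rich aryl bromide may be slow and Wurtz-type homocoupling may then lower the titre of the reagent. The fallback sets out from 7: bromine–lithium exchange with n-BuLi in THF at −78 °C gives [4-(benzyloxy)-3,5-dimethoxyphenyl]lithium F6, which is transmetallated with MgBr2·OEt2 to the same reagent 8, where the route is rejoined.

## Further compounds

F1 | step 5 | ethyl (4R)-4-[4-(benzyloxy)-3,5-dimethoxybenzyl]-2-oxotetrahydrofuran-3-carboxylate (C3 epimers) | CCOC(=O)C1C(=O)OC[C@@H]1Cc1cc(OC)c(OCc2ccccc2)c(OC)c1
F2 | step 6 | 2-[4-(benzyloxy)-3-methoxybenzyl]-2-{(2R)-1-[4-(benzyloxy)-3,5-dimethoxyphenyl]-3-hydroxypropan-2-yl}propanedioic acid | OC[C@H](Cc1cc(OC)c(OCc2ccccc2)c(OC)c1)C(Cc1ccc(OCc2ccccc2)c(OC)c1)(C(O)=O)C(O)=O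
F3 | step 6 | (4R)-3-[4-(benzyloxy)-3-methoxybenzyl]-4-[4-(benzyloxy)-3,5-dimethoxybenzyl]-2-oxotetrahydrofuran-3-carboxylic acid (C3 epimers) | OC(=O)C1(Cc2ccc(OCc3ccccc3)c(OC)c2)C(=O)OC[C@@H]1Cc1cc(OC)c(OCc2ccccc2)c(OC)c1
F4 | step 1 | (R)-glycidol, (2R)-oxiran-2-ylmethanol | OC[C@@H]1CO1
F5 | step 1 | (2S)-oxiran-2-ylmethyl trifluoromethanesulfonate | FC(F)(F)S(=O)(=O)OC[C@@H]1CO1
F6 | step 3 | [4-(benzyloxy)-3,5-dimethoxyphenyl]lithium | [Li]c1cc(OC)c(OCc2ccccc2)c(OC)c1
A1 | alternative 1 | O-{(2R,3E)-2-[4-(benzyloxy)-3,5-dimethoxybenzyl]-4-[4-(benzyloxy)-3-methoxyphenyl]but-3-en-1-yl} Se-phenyl carbonoselenoate | O=C([Se]c1ccccc1)OC[C@H](Cc1cc(OC)c(OCc2ccccc2)c(OC)c1)/C=C/c1ccc(OCc2ccccc2)c(OC)c1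
A2 | alternative 1 | (3R,4R)-3-[4-(benzyloxy)-3-methoxybenzyl]-4-[4-(benzyloxy)-3,5-dimethoxybenzyl]dihydrofuran-2(3H)-one (identical with 13) | COc1cc(C[C@H]2C(=O)OC[C@@H]2Cc2cc(OC)c(OCc3ccccc3)c(OC)c2)ccc1OCc1ccccc1
A3 | alternative 2 | ethyl (3R,4R)-4-[4-(benzyloxy)-3,5-dimethoxybenzyl]-3-[3-(dimethylamino)-2-formylprop-2-en-1-yl]-2-oxotetrahydrofuran-3-carboxylate (alkene geometry not defined) | CCOC(=O)[C@]1(CC(C=O)=CN(C)C)C(=O)OC[C@@H]1Cc1cc(OC)c(OCc2ccccc2)c(OC)c1
A4 | alternative 2 | methoxyacetone, 1-methoxypropan-2-one | COCC(C)=O
A5 | alternative 2 | ethyl (3R,4R)-4-[4-(benzyloxy)-3,5-dimethoxybenzyl]-3-(4-hydroxy-3-methoxybenzyl)-2-oxotetrahydrofuran-3-carboxylate | CCOC(=O)[C@]1(Cc2ccc(O)c(OC)c2)C(=O)OC[C@@H]1Cc1cc(OC)c(OCc2ccccc2)c(OC)c1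
A6 | alternative 3 | 3-[4-(benzyloxy)-3,5-dimethoxybenzyl]cyclobutan-1-one | O=C1CC(Cc2cc(OC)c(OCc3ccccc3)c(OC)c2)C1
A7 | alternative 3 | (4R)-4-[4-(benzyloxy)-3,5-dimethoxybenzyl]dihydrofuran-2(3H)-one | O=C1C[C@@H](Cc2cc(OC)c(OCc3ccccc3)c(OC)c2)CO1
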